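Ring B is cut at C5–C6 and C9–C10, which divides the target into an enantioenriched ring A allyl carbamate and a racemic ring C vinylogous ester aldehyde. The feature used is the 1,4-relation of the C1 and C6 oxygens across the C10–C5 ring fusion: the C1 carbamate reacts first as a C5 homoenolate towards the C6 aldehyde and then as a C10 enol towards the C9 carbonyl. One pot thus closes ring B, relays the single catalyst-made C1 stereocenter to C5 and C10, and gives the trans-fused A/B/C enone. Ring D (C11–C15, C13–C16) is then grown on ring C by alkylation, dienol aldol closure, redox adjustment and methylenation.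

Key step: step 5

Numbering used throughout (kaurane-type): ring A = C1–C5 and C10 (C1 bears OAc, C4 the geminal methyls, C10 the methyl C20); ring B = C5–C10 (C6 bears OAc); ring C = C8, C9, C11, C12, C13, C14 (C8=C9, C12–OH); the two-carbon bridge C15(=O)–C16(=C17H2) joins C11 and C13. α is the face of C20, β the opposite face. The target is (1S,5R,6S,10R,11R,12S,13R).

Remark on the chemistry (assumption): lithiation of the carbamate by s-BuLi/TMEDA is taken as retentive and the lithium–titanium exchange with ClTi(OiPr)3 as invertive, followed by a syn-SE′ addition. If the exchange proved retentive, the enantiomeric catalyst would be used in step 1.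

Remark: aldehyde 8 is racemic at C8. Compounds 11–19 are therefore carried as C8 epimers (17–19 also as C13 epimers), and their SMILES leave these centres open. Step 11 erases C8 and equilibrates C13.

Step 1
Reactants: 1 2,4,4-trimethylcyclohex-2-en-1-one
Product: 2 (1S)-2,4,4-trimethylcyclohex-2-en-1-ol
Conditions: (R)-2-methyl-CBS-oxazaborolidine (10 mol%), BH3·SMe2, THF, −20 °C; MeOH quench
Reagents that add atoms: none
Why: Corey–Bakshi–Shibata reduction, in which the 2-methyl-substituted alkenyl side of the enone acts as the large group, so that the (R)-catalyst should deliver hydride to the face that gives the (S)-allylic alcohol, the only stereocenter made by catalysis in the route.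

Step 2
Reactants: 2 (1S)-2,4,4-trimethylcyclohex-2-en-1-ol
Product: 3 (1S)-2,4,4-trimethylcyclohex-2-en-1-yl N,N-diisopropylcarbamate
Conditions: iPr2NC(O)Cl, pyridine, 90 °C
Reagents that add atoms: N,N-diisopropylcarbamoyl chloride, CC(C)N(C(C)C)C(Cl)=O
Why: O-carbamoylation of the secondary allylic alcohol installs the directing and carbanion-stabilising group needed for the homoaldol reaction without touching the stereocenter.

Step 3
Reactants: 4 3-ethoxycyclohex-2-en-1-one
Product: 6 rac-6-allyl-3-ethoxycyclohex-2-en-1-one, via lithium enolate 5 (not isolated)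
Conditions: LiN(iPr)2 (commercial solution), THF, −78 °C; allyl bromide, −78 → 0 °C
Reagents that add atoms: allyl bromide, C=CCBr
Why: Stork–Danheiser kinetic α′-alkylation, in which C6 of the vinylogous ester is deprotonated and C-allylated, places the future C7–C6 unit on C8 next to the carbonyl carbon that becomes C9.

Step 4
Reactants: 6 rac-6-allyl-3-ethoxycyclohex-2-en-1-one
Product: 8 rac-2-(4-ethoxy-2-oxocyclohex-3-en-1-yl)acetaldehyde, via diol 7 (not isolated)
Conditions: OsO4 (2 mol%), NaIO4, 2,6-lutidine, dioxane/H2O, 20 °C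
Reagents that add atoms: sodium periodate (source of the aldehyde oxygen, passed on through OsO4), [Na+].[O-]I(=O)(=O)=O
Why: Lemieux–Johnson cleavage, in which OsO4 dihydroxylates the terminal alkene in preference to the push–pull enol ether alkene and NaIO4 cleaves the diol to the aldehyde.

Step 5
Reactants: 3 (1S)-2,4,4-trimethylcyclohex-2-en-1-yl N,N-diisopropylcarbamate; 8 rac-2-(4-ethoxy-2-oxocyclohex-3-en-1-yl)acetaldehyde
Product: 12 (5R,6R,10R)-6β-hydroxy-1,12-dioxo A/B-trans tricyclic 9(11)-enone (C8 epimers), via lithiated carbamate 9 (not isolated), via allyltitanium 10 (not isolated), via homoaldol adduct 11 (not isolated)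
Conditions: 3, s-BuLi, TMEDA, Et2O, −78 °C; ClTi(OiPr)3, −78 °C; 8, −78 → −40 °C; then CH2Cl2, BF3·OEt2, −78 → 0 °C; aq. NaHCO3
Reagents that add atoms: water, O
Why: Retentive lithiation of 3 and invertive lithium–titanium exchange give allyltitanium 10, which adds to the aldehyde of 8 at its γ-carbon C5 through a closed Zimmerman–Traxler chair (syn-SE′, Hoppe homoaldol reaction), so that C5–C6 forms on the ring A face that carried the C1 oxygen and the C1 configuration is transferred to C5; the C6 carbinol configuration is of no consequence because C6 is oxidised in step 6. BF3·OEt2 then complexes the vinylogous ester carbonyl and the enol carbamate carbon C10 adds to C9 (Mukaiyama aldol-type addition, ring B closed in a 6-exo-trig mode); loss of the C9 oxygen and hydrolysis of the ethoxy-oxocarbenium and of the O-carbamoyl oxocarbenium on work-up give the transposed C9=C11–C12=O enone (Stork–Danheiser transposition) and the C1 ketone. The closest known reaction types are the titanium homoaldol reaction of metalated allyl carbamates and the Lewis-acid-mediated intramolecular addition of enol carbamates to carbonyl acceptors. C10 is set by the C5 stereocenter through the tether: closure on the α-face would place C9 syn-axial to the axial C4 methyl group, so β-face closure to the trans A/B fusion is expected. The step needs γ- over α-attack of the allyl metal and aldehyde over ketone selectivity, both secured by the alkoxytitanium counter-ion, and C9 over C12 attack in the cyclisation, secured by the tether, which allows only the six-membered ring. The C8 center of racemic 8 is carried as a mixture and erased in step 11.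

Step 6
Reactants: 12 (5R,6R,10R)-6β-hydroxy-1,12-dioxo A/B-trans tricyclic 9(11)-enone
Product: 13 (5R,10R)-1,6,12-trioxo A/B-trans tricyclic 9(11)-enone (C8 epimers)
Conditions: Dess–Martin periodinane, NaHCO3, CH2Cl2, 0 → 20 °C
Reagents that add atoms: none
Why: Dess–Martin oxidation removes the wrongly configured C6 carbinol center under buffered conditions that should not epimerise C5, so that C6 can be reset by hydride from the β-face.

Step 7
Reactants: 13 (5R,10R)-1,6,12-trioxo A/B-trans tricyclic 9(11)-enone
Product: 14 (1S,5R,6S,10R)-1α,6α-dihydroxy A/B-trans tricyclic 9(11)-en-12-one (C8 epimers)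
Conditions: NaBH4, MeOH/CH2Cl2, −40 → −20 °C
Reagents that add atoms: none
Why: Substrate-controlled hydride reduction, in which the small hydride should attack both saturated ketones from the β-face (axial attack at C1 giving the equatorial 1α-alcohol, equatorial attack at C6 giving the axial 6α-alcohol because the α-face is blocked by the syn-axial C20 and 4α-methyl groups), while the β,β-disubstituted conjugated enone reacts more slowly.

Step 8
Reactants: 14 (1S,5R,6S,10R)-1α,6α-dihydroxy A/B-trans tricyclic 9(11)-en-12-one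
Product: 15 (1S,5R,6S,10R)-1α,6α-diacetoxy A/B-trans tricyclic 9(11)-en-12-one (C8 epimers)
Conditions: Ac2O, DMAP, pyridine, 50 °C
Reagents that add atoms: acetic anhydride, CC(=O)OC(C)=O
Why: DMAP-catalysed acetylation esterifies the equatorial 1α-hydroxyl and, on warming, the hindered axial 6α-hydroxyl, after which no protecting group is needed.

Step 9
Reactants: 15 (1S,5R,6S,10R)-1α,6α-diacetoxy A/B-trans tricyclic 9(11)-en-12-one
Product: 17 13-allyl-1α,6α-diacetoxy A/B-trans tricyclic 9(11)-en-12-one (C8 and C13 epimers), via lithium dienolate 16 (not isolated)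
Conditions: LiN(SiMe3)2 (commercial solution), THF, −78 °C; allyl bromide, DMPU, −78 → −20 °C
Reagents that add atoms: allyl bromide, C=CCBr
Why: Kinetic α′-deprotonation of the enone at C13 by a base too weak to enolise the acetates, followed by C-allylation of the enolate, installs the carbons that become C16 and C15.

Step 10
Reactants: 17 13-allyl-1α,6α-diacetoxy A/B-trans tricyclic 9(11)-en-12-one
Product: 19 1α,6α-diacetoxy-13-(2-oxoethyl) A/B-trans tricyclic 9(11)-en-12-one (C8 and C13 epimers), via diol 18 (not isolated)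
Conditions: OsO4 (2 mol%), NaIO4, 2,6-lutidine, dioxane/H2O, 20 °C
Reagents that add atoms: sodium periodate (source of the aldehyde oxygen, passed on through OsO4), [Na+].[O-]I(=O)(=O)=O
Why: Lemieux–Johnson cleavage of the terminal alkene, the electron-poor trisubstituted enone alkene being left untouched.

Step 11
Reactants: 19 1α,6α-diacetoxy-13-(2-oxoethyl) A/B-trans tricyclic 9(11)-en-12-one
Product: 20 (1S,5R,6S,10R,11S,13R,15R)-1α,6α-diacetoxy-15-hydroxy-12-oxo tetracycle with C8=C9 (bicyclo[3.2.1]octene rings C/D; 15-OH exo)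
Conditions: TsOH·H2O (20 mol%), CH2Cl2 (0.01 M), 20 °C
Reagents that add atoms: none
Why: Acid-catalysed intramolecular aldol addition through the linear dienol C12(OH)=C11–C9=C8 should close ring D in a 5-exo-trig mode at C11 on the β-face (the α-face is shielded by the axial C20 methyl group), moving the alkene to C8=C9 and erasing the C8 center, while C13 equilibrates by enolisation so that only the β-oriented side chain cyclises, the 15-hydroxyl settles exo (hydrogen-bonded to the C12 carbonyl) and reconjugation is impossible because C11 has become a bridgehead.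

Step 12
Reactants: 20 (1S,5R,6S,10R,11S,13R,15R)-1α,6α-diacetoxy-15-hydroxy-12-oxo tetracycle
Product: 22 (1S,5R,6S,10R,11S,12S,13R,15R)-1α,6α-diacetoxy-12,15-dihydroxy tetracycle (syn-1,3-diol), via boron chelate 21 (not isolated)
Conditions: Et2BOMe, THF/MeOH (4:1), −78 °C; NaBH4, −78 °C; AcOH; MeOH co-evaporation
Reagents that add atoms: none
Why: Narasaka–Prasad reduction, in which the diethylboron chelate between the exo 15-oxygen and the C12 carbonyl covers the face of the C15–C16 bridge, so that external hydride should attack C12 from the face of the C9=C8–C14 bridge and give the 12-hydroxyl syn to the two-carbon bridge (12S).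

Step 13
Reactants: 22 (1S,5R,6S,10R,11S,12S,13R,15R)-1α,6α-diacetoxy-12,15-dihydroxy tetracycle
Product: 23 (1S,5R,6S,10R,11R,12S,13R)-1α,6α-diacetoxy-12-hydroxy-15-oxo tetracycle (the target without its exocyclic methylene)
Conditions: TEMPO (20 mol%), PhI(OAc)2 (1.1 equiv), CH2Cl2, 20 °C
Reagents that add atoms: none
Why: Oxoammonium (TEMPO) oxidation should select the 15-hydroxyl, because oxidation at the one-carbon bridge C12, which is flanked by two bridgeheads, would create a more strained bridging ketone; material oxidised at C12 instead is compound 20 and can be returned to step 12.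

Step 14
Reactants: 23 (1S,5R,6S,10R,11R,12S,13R)-1α,6α-diacetoxy-12-hydroxy-15-oxo tetracycle
Product: 25 1α,6α-diacetoxyjungermannenone C, via Mannich base 24 (not isolated)
Conditions: (CH2O)n, iPr2NH2+ CF3CO2−, CF3CO2H (cat.), THF, 65 °C
Reagents that add atoms: formaldehyde (as paraformaldehyde), C=O
Why: Mannich-type α-methylenation (aminomethylation then β-elimination of the amine) can take place only at C16, since the other α-carbon C11 is a bridgehead that cannot enolise, and the weakly acidic medium should spare the β-hydroxy ketone and the acetates.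

Compound list
1 | 2,4,4-trimethylcyclohex-2-en-1-one | CC1=CC(C)(C)CCC1=O | starting material
2 | (1S)-2,4,4-trimethylcyclohex-2-en-1-ol | O[C@H]1CCC(C)(C)C=C1C | intermediate
3 | (1S)-2,4,4-trimethylcyclohex-2-en-1-yl N,N-diisopropylcarbamate | CC(C)N(C(C)C)C(=O)O[C@H]1CCC(C)(C)C=C1C | intermediate
4 | 3-ethoxycyclohex-2-en-1-one | CCOC1=CC(=O)CCC1 | starting material
5 | kinetic lithium enolate of 4 (C6 deprotonated) | CCOC1=CC(O[Li])=CCC1 | intermediate
6 | rac-6-allyl-3-ethoxycyclohex-2-en-1-one | CCOC1=CC(=O)C(CC=C)CC1 | intermediate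
7 | 6-(2,3-dihydroxypropyl)-3-ethoxycyclohex-2-en-1-one | CCOC1=CC(=O)C(CC(O)CO)CC1 | intermediate
8 | rac-2-(4-ethoxy-2-oxocyclohex-3-en-1-yl)acetaldehyde | CCOC1=CC(=O)C(CC=O)CC1 | intermediate
9 | C1-lithiated carbamate (Li on the face of the former C1–H) | [Li][C@]1(OC(=O)N(C(C)C)C(C)C)CCC(C)(C)C=C1C | intermediate
10 | C1-triisopropoxytitanium allyl carbamate (Ti on the opposite, α-face) | CC(C)O[Ti](OC(C)C)(OC(C)C)[C@@]1(OC(=O)N(C(C)C)C(C)C)CCC(C)(C)C=C1C | intermediate
11 | (5R,6R)-homoaldol adduct: ring A C1=C10 enol carbamate with the C5 side chain CH(OH)–CH2–(4-ethoxy-2-oxocyclohex-3-en-1-yl), C8 epimers | CCOC1=CC(=O)C(C[C@@H](O)[C@@H]2C(C)(C)CCC(OC(=O)N(C(C)C)C(C)C)=C2C)CC1 | intermediate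
12 | (5R,6R,10R)-6β-hydroxy-4,4,10-trimethyl A/B-trans tricycle with C1 ketone and C9=C11–C12=O enone, C8 epimers | O=C1CCC2C[C@@H](O)[C@@H]3C(C)(C)CCC(=O)[C@@]3(C)C2=C1 | intermediate
13 | (5R,10R)-1,6,12-trione with C9=C11, C8 epimers | O=C1CCC2CC(=O)[C@@H]3C(C)(C)CCC(=O)[C@@]3(C)C2=C1 | intermediate
14 | (1S,5R,6S,10R)-1α,6α-diol with C9=C11–C12=O enone, C8 epimers | O=C1CCC2C[C@H](O)[C@@H]3C(C)(C)CC[C@H](O)[C@@]3(C)C2=C1 | intermediate
15 | (1S,5R,6S,10R)-1α,6α-diacetate with C9=C11–C12=O enone, C8 epimers | O=C1CCC2C[C@H](OC(C)=O)[C@@H]3C(C)(C)CC[C@H](OC(C)=O)[C@@]3(C)C2=C1 | intermediate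
16 | cross-conjugated lithium dienolate of 15 (C12–OLi, C12=C13, C9=C11) | [Li]OC1=CCC2C[C@H](OC(C)=O)[C@@H]3C(C)(C)CC[C@H](OC(C)=O)[C@@]3(C)C2=C1 | intermediate
17 | 13-allyl derivative of 15, C8 and C13 epimers | O=C1C(CC=C)CC2C[C@H](OC(C)=O)[C@@H]3C(C)(C)CC[C@H](OC(C)=O)[C@@]3(C)C2=C1 | intermediate
18 | 13-(2,3-dihydroxypropyl) derivative of 15 | O=C1C(CC(O)CO)CC2C[C@H](OC(C)=O)[C@@H]3C(C)(C)CC[C@H](OC(C)=O)[C@@]3(C)C2=C1 | intermediate
19 | 13-(2-oxoethyl) derivative of 15, C8 and C13 epimers | O=C1C(CC=O)CC2C[C@H](OC(C)=O)[C@@H]3C(C)(C)CC[C@H](OC(C)=O)[C@@]3(C)C2=C1 | intermediate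
20 | (1S,5R,6S,10R,11S,13R,15R)-1α,6α-diacetoxy-15-hydroxy (exo) tetracycle with C12 ketone, C16H2 and C8=C9 | C1[C@@H](O)[C@@H]2C3=C(C[C@H](OC(C)=O)[C@@H]4C(C)(C)CC[C@H](OC(C)=O)[C@@]34C)C[C@H]1C2=O | intermediate
21 | O15-diethylboryl ether of 20 (boron chelated to the C12 carbonyl) | C1[C@@H](OB(CC)CC)[C@@H]2C3=C(C[C@H](OC(C)=O)[C@@H]4C(C)(C)CC[C@H](OC(C)=O)[C@@]34C)C[C@H]1C2=O | intermediate
22 | (1S,5R,6S,10R,11S,12S,13R,15R)-1α,6α-diacetoxy-12,15-diol (12-OH syn to the C15–C16 bridge, 15-OH exo) | C1[C@@H](O)[C@@H]2C3=C(C[C@H](OC(C)=O)[C@@H]4C(C)(C)CC[C@H](OC(C)=O)[C@@]34C)C[C@H]1[C@@H]2O | intermediate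
23 | (1S,5R,6S,10R,11R,12S,13R)-1α,6α-diacetoxy-12-hydroxy-15-ketone with C16H2 | C1C(=O)[C@@H]2C3=C(C[C@H](OC(C)=O)[C@@H]4C(C)(C)CC[C@H](OC(C)=O)[C@@]34C)C[C@H]1[C@@H]2O | intermediate
24 | 16-(diisopropylaminomethyl) derivative of 23 (C16 unassigned) | CC(C)N(C(C)C)CC1C(=O)[C@@H]2C3=C(C[C@H](OC(C)=O)[C@@H]4C(C)(C)CC[C@H](OC(C)=O)[C@@]34C)C[C@H]1[C@@H]2O | intermediate
25 | 1α,6α-diacetoxyjungermannenone C, (1S,5R,6S,10R,11R,12S,13R) | C=C1C(=O)[C@@H]2C3=C(C[C@H](OC(C)=O)[C@@H]4C(C)(C)CC[C@H](OC(C)=O)[C@@]34C)C[C@H]1[C@@H]2O | target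

Total step count: 14. Longest linear sequence: 12 steps (steps 1, 2 and 5–14; the branch through steps 3 and 4 is equally long).

Steps most likely to fail

Step 5. The complexed vinylogous ester may be too weak an electrophile for the enol carbamate, so that ring B does not close or the C6 oxygen adds to C9 instead; closure to the cis A/B fusion is the second danger. The fallback separates the two bond formations and uses an enone acceptor. It sets out from 6 and 3. Reduction of 6 with iBu2AlH and acidic work-up (Stork–Danheiser transposition) would give 4-allylcyclohex-2-en-1-one F1. Lemieux–Johnson cleavage would give 2-(4-oxocyclohex-2-en-1-yl)acetaldehyde F2. The homoaldol addition of 3 (first stage of step 5) would give the isolated enol carbamate adduct F3. Me3SiOTf would then bring about an intramolecular Mukaiyama–Michael addition of C10 to the enone β-carbon C9, which leaves the acceptor as the regiodefined tricyclic silyl enol ether F4. Saegusa–Ito oxidation with Pd(OAc)2 in MeCN would restore the C9=C11 enone, and acidic work-up would remove the 6-O-silyl group, so that the route is rejoined at 12.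

Step 11. Enolisation may take place at the aldehyde instead of at the γ-position of the enone, leading to self-condensation, or the side chain on C13 may not reach the β-axial position. The fallback deconjugates first and sets out from 17. LiN(SiMe3)2 under equilibrating conditions, followed by kinetic protonation with AcOH at −78 °C, would give the β,γ-unsaturated ketone F5 (C8=C9, C11H2). Lemieux–Johnson cleavage of the terminal alkene would give the aldehyde F6. Its doubly activated C11 methylene should then undergo the intramolecular aldol addition with Et3N in CH2Cl2, returning the route at 20.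

Step 13. The two secondary hydroxyl groups may not be told apart, so that oxidation takes place at C12 or at both carbinols. The fallback uses orthogonal silyl ethers and sets out from 20. Et3SiOTf with 2,6-lutidine would give the 15-O-triethylsilyl ether F7. NaBH4 would reduce C12 from the face opposite to the exo silyl ether and give the 12-alcohol F8. tBuMe2SiOTf would give the bis-silyl ether F9. PPTS in MeOH would free the 15-hydroxyl to give F10. Dess–Martin oxidation would give the 15-ketone F11, and the methylenation of step 14 would give the silylated enone F12. HF·pyridine would finally remove the 12-O-silyl group, returning the route at 25.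

Further compounds
F1 | step 5 | 4-allylcyclohex-2-en-1-one | C=CCC1CCC(=O)C=C1
F2 | step 5 | 2-(4-oxocyclohex-2-en-1-yl)acetaldehyde | O=CCC1CCC(=O)C=C1
F3 | step 5 | (5R,6R)-homoaldol adduct of 3 and F2 (C1=C10 enol carbamate, 4-oxocyclohex-2-en-1-yl end group) | O=C1CCC(C[C@@H](O)[C@@H]2C(C)(C)CCC(OC(=O)N(C(C)C)C(C)C)=C2C)C=C1
F4 | step 5 | (5R,6R,10S)-tricyclic C1 ketone with 6β-trimethylsilyloxy group and C11=C12 trimethylsilyl enol ether | C[Si](C)(C)OC1=CC2C(CC1)C[C@@H](O[Si](C)(C)C)[C@@H]1C(C)(C)CCC(=O)[C@@]21C
F5 | step 11 | 13-allyl-1α,6α-diacetoxy A/B-trans tricyclic 8(9)-en-12-one | O=C1CC2=C(C[C@H](OC(C)=O)[C@@H]3C(C)(C)CC[C@H](OC(C)=O)[C@@]23C)CC1CC=C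
F6 | step 11 | 1α,6α-diacetoxy-13-(2-oxoethyl) A/B-trans tricyclic 8(9)-en-12-one | O=C1CC2=C(C[C@H](OC(C)=O)[C@@H]3C(C)(C)CC[C@H](OC(C)=O)[C@@]23C)CC1CC=O
F7 | step 13 | 15-O-triethylsilyl ether of 20 | C1[C@@H](O[Si](CC)(CC)CC)[C@@H]2C3=C(C[C@H](OC(C)=O)[C@@H]4C(C)(C)CC[C@H](OC(C)=O)[C@@]34C)C[C@H]1C2=O
F8 | step 13 | 15-O-triethylsilyl ether of 22 | C1[C@@H](O[Si](CC)(CC)CC)[C@@H]2C3=C(C[C@H](OC(C)=O)[C@@H]4C(C)(C)CC[C@H](OC(C)=O)[C@@]34C)C[C@H]1[C@@H]2O
F9 | step 13 | 12-O-tert-butyldimethylsilyl-15-O-triethylsilyl ether of 22 | C1[C@@H](O[Si](CC)(CC)CC)[C@@H]2C3=C(C[C@H](OC(C)=O)[C@@H]4C(C)(C)CC[C@H](OC(C)=O)[C@@]34C)C[C@H]1[C@@H]2O[Si](C)(C)C(C)(C)C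
F10 | step 13 | 12-O-tert-butyldimethylsilyl ether of 22 | C1[C@@H](O)[C@@H]2C3=C(C[C@H](OC(C)=O)[C@@H]4C(C)(C)CC[C@H](OC(C)=O)[C@@]34C)C[C@H]1[C@@H]2O[Si](C)(C)C(C)(C)C
F11 | step 13 | 12-O-tert-butyldimethylsilyl ether of 23 | C1C(=O)[C@@H]2C3=C(C[C@H](OC(C)=O)[C@@H]4C(C)(C)CC[C@H](OC(C)=O)[C@@]34C)C[C@H]1[C@@H]2O[Si](C)(C)C(C)(C)C
F12 | step 13 | 12-O-tert-butyldimethylsilyl ether of 25 | C=C1C(=O)[C@@H]2C3=C(C[C@H](OC(C)=O)[C@@H]4C(C)(C)CC[C@H](OC(C)=O)[C@@]34C)C[C@H]1[C@@H]2O[Si](C)(C)C(C)(C)C
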